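**Retrosynthetic overview**
1. The three angelate esters are cut last: the C2 and C11 esters from diol mono-angelate 20 and angelic anhydride 17, the C1 ester from tricyclic alcohol 16, where C1 carries the only free hydroxyl.
2. The cyclobutane, the cyclohexenone and the bridged seven-membered ring arise together from eleven-membered trienone 15 by a transannular crossed [2+2] photocycloaddition.
3. The eleven-membered ring comes from acyclic ynal 13 by a nickel-catalysed methylative aldehyde–alkyne macrocyclisation, followed by allylic oxidation.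
4. Ynal 13 is assembled from (S)-pantolactone (bought stereocentre), an alkoxyallenylzinc (sets two more stereocentres) and a five-carbon nitrile phosphonate.
5. Ring order: eleven-membered carbocycle first, then the four-, six- and seven-membered rings in the single photochemical step.

Assumption: compounds 1, 4, 10 and 17 are purchased; labels C1–C11 in the Why lines are the ring carbons in the order they appear in the target SMILES (C1, C2, C11 carry the esters, C3 is CMe2, C6 is the ketone carbon, C8 and C10 carry methyl).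

**Step 1**
Reactants: 1 (S)-pantolactone
Product: 2 (3S)-3-(methoxymethoxy)-4,4-dimethyloxolan-2-one
Conditions: MOMCl, i-Pr2NEt, CH2Cl2, 0 °C to reflux
Reagents that add atoms: chloromethyl methyl ether, COCCl
Why: MOM ether formation (O-alkylation) protects the purchased C2 carbinol as a chelating ether without touching the stereocentre.

**Step 2**
Reactants: 2 (3S)-3-(methoxymethoxy)-4,4-dimethyloxolan-2-one
Product: 3 (3S)-3-(methoxymethoxy)-4,4-dimethyloxolan-2-ol (anomeric mixture)
Conditions: i-Bu2AlH (1.2 equiv), CH2Cl2, −78 °C; aq. potassium sodium tartrate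
Reagents that add atoms: none
Why: Low-temperature hydride half-reduction of a γ-lactone stops at the lactol because the tetrahedral aluminate is stable at −78 °C.

**Step 3**
Reactants: 4 3-(trimethylsilyl)prop-2-yn-1-ol
Product: 5 [3-(methoxymethoxy)prop-1-yn-1-yl]trimethylsilane
Conditions: MOMCl, i-Pr2NEt, CH2Cl2, 0 °C to rt
Reagents that add atoms: chloromethyl methyl ether, COCCl
Why: MOM ether formation gives the propargyl ether needed for α-lithiation, with the silyl group blocking the alkyne terminus.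

**Step 4**
Reactants: 3 (3S)-3-(methoxymethoxy)-4,4-dimethyloxolan-2-ol; 5 [3-(methoxymethoxy)prop-1-yn-1-yl]trimethylsilane
Product: 8 (3S,4R,5S)-3,5-bis(methoxymethoxy)-2,2-dimethyl-7-(trimethylsilyl)hept-6-yne-1,4-diol, via lithiated propargyl ether 6 (not isolated), via allenylzinc bromide 7 (not isolated)
Conditions: 5 (2.5 equiv), s-BuLi, Et2O, −78 °C; ZnBr2, −78 to −20 °C; then 3, −78 °C to rt; aq. NH4Cl
Reagents that add atoms: none
Why: γ-Alkoxyallenylzinc addition (SE2') to the open aldehyde form of the lactol: the rapidly racemising allenylzinc reacts through a cyclic chair transition state to give the anti C1/C11 diol relationship, and zinc chelation between the aldehyde oxygen and the α-OMOM group (Cram chelate, attack opposite the bulky CMe2 arm) sets C1 syn to the purchased C2 centre.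

**Step 5**
Reactants: 8 (3S,4R,5S)-3,5-bis(methoxymethoxy)-2,2-dimethyl-7-(trimethylsilyl)hept-6-yne-1,4-diol
Product: 9 (4S,5R)-4-(methoxymethoxy)-5-[(1S)-1-(methoxymethoxy)-3-(trimethylsilyl)prop-2-yn-1-yl]-3,3-dimethyloxolan-2-ol (anomeric mixture)
Conditions: TEMPO (10 mol %), PhI(OAc)2 (1.1 equiv), CH2Cl2, 0 °C to rt
Reagents that add atoms: none
Why: Oxoammonium (TEMPO) oxidation is selective for the primary alcohol, the hydroxy aldehyde closes to the five-membered lactol, and limiting the oxidant to one equivalent avoids the lactone.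

**Step 6**
Reactants: 9 (4S,5R)-4-(methoxymethoxy)-5-[(1S)-1-(methoxymethoxy)-3-(trimethylsilyl)prop-2-yn-1-yl]-3,3-dimethyloxolan-2-ol; 10 diethyl [(2E)-3-cyano-2-methylprop-2-en-1-yl]phosphonate
Product: 12 (2E,4E,7S,8S,9S)-8-hydroxy-7,9-bis(methoxymethoxy)-3,6,6-trimethylundeca-2,4-dien-10-ynenitrile, via C-silylated dienenitrile 11 (not isolated)
Conditions: 10 (2.2 equiv), NaH, THF, 0 °C to rt; then MeOH, K2CO3 (cat.), rt
Reagents that add atoms: none
Why: Vinylogous Horner–Wadsworth–Emmons olefination of the lactol (reacting as its non-enolisable neopentyl aldehyde) gives the new E alkene, the 2E geometry comes from the reagent (minor 2Z isomer removed by chromatography), and methanolic carbonate then cleaves the alkynyl C–Si bond.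

**Step 7**
Reactants: 12 (2E,4E,7S,8S,9S)-8-hydroxy-7,9-bis(methoxymethoxy)-3,6,6-trimethylundeca-2,4-dien-10-ynenitrile
Product: 13 (2E,4E,7S,8S,9S)-8-hydroxy-7,9-bis(methoxymethoxy)-3,6,6-trimethylundeca-2,4-dien-10-ynal
Conditions: i-Bu2AlH (2.5 equiv), toluene, −78 °C; aq. potassium sodium tartrate, then SiO2
Reagents that add atoms: water, O
Why: Hydride reduction of the conjugated nitrile stops at the N-aluminoimine, which hydrolyses to the dienal on work-up (standard retinoid nitrile-to-aldehyde reduction), while the alkyne and MOM ethers are inert at −78 °C.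

**Step 8**
Reactants: 13 (2E,4E,7S,8S,9S)-8-hydroxy-7,9-bis(methoxymethoxy)-3,6,6-trimethylundeca-2,4-dien-10-ynal
Product: 14 (2E,4E,7S,8S,9S,10E)-7,9-bis(methoxymethoxy)-3,6,6,10-tetramethylcycloundeca-2,4,10-triene-1,8-diol (epimers at the new carbinol C1 of the ring name)
Conditions: Ni(cod)2 (20 mol %), IMes (20 mol %), Me2Zn (3 equiv), THF, 0 °C to rt, syringe-pump addition of 13 to 3 mM; aq. NH4Cl
Reagents that add atoms: dimethylzinc, C[Zn]C
Why: Proposed new method: nickel-catalysed methylative ynal macrocyclisation, in which zerovalent nickel couples the aldehyde with the unsubstituted alkyne terminus (favoured by the carbene ligand, endo mode) to an oxanickelacyclopentene, Me2Zn transfers methyl to nickel, and C(sp2)–CH3 reductive elimination gives the E trisubstituted alkene by syn addition, so the C5–C6 bond, the C10 methyl and the eleven-membered ring form in one operation; the closest known reactions are nickel-catalysed alkylative aldehyde–alkyne couplings with organozincs (small rings and three-component couplings) and nickel-catalysed reductive ynal macrocyclisations of larger rings, and the new carbinol centre is removed in step 9.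

**Step 9**
Reactants: 14 (2E,4E,7S,8S,9S,10E)-7,9-bis(methoxymethoxy)-3,6,6,10-tetramethylcycloundeca-2,4,10-triene-1,8-diol
Product: 15 (2E,4E,7S,8S,9S,10E)-8-hydroxy-7,9-bis(methoxymethoxy)-3,6,6,10-tetramethylcycloundeca-2,4,10-trien-1-one
Conditions: MnO2 (20 equiv), CH2Cl2, rt, dark
Reagents that add atoms: none
Why: MnO2 allylic oxidation converts only the doubly allylic carbinol to the cross-conjugated trienone and leaves the non-allylic C1 hydroxyl alone.

**Step 10**
Reactants: 15 (2E,4E,7S,8S,9S,10E)-8-hydroxy-7,9-bis(methoxymethoxy)-3,6,6,10-tetramethylcycloundeca-2,4,10-trien-1-one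
Product: 16 (1R,2R,3S,4R,5S,7S,8R)-4-hydroxy-3,5-bis(methoxymethoxy)-2,6,6,11-tetramethyltricyclo[5.4.0.0(2,8)]undec-10-en-9-one
Conditions: 2-isopropylthioxanthone (20 mol %), 405 nm LEDs, degassed MeCN, 2 mM, 0 °C
Reagents that add atoms: none
Why: Transannular crossed enone–alkene [2+2] photocycloaddition under triplet sensitisation: energy transfer reaches only the dienone (not the rigid product enone), E/Z equilibration at C7=C8 lets the dienone terminus C4 bond to the unsubstituted end C5 of the C5=C10 alkene (bonding of neopentyl C4 to fully substituted C10 is sterically blocked), the resulting C9/C10 biradical collapses at C9 to restore the enone, the tricyclic topology fixes C4, C5, C9 and C10 relative to one another, and the allylic C11 centre selects the face (new C9–C10 bond anti to the C11–O bond, on the side of H-11).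

**Step 11**
Reactants: 16 (1R,2R,3S,4R,5S,7S,8R)-4-hydroxy-3,5-bis(methoxymethoxy)-2,6,6,11-tetramethyltricyclo[5.4.0.0(2,8)]undec-10-en-9-one; 17 angelic anhydride
Product: 18 (1R,2R,3S,4R,5S,7S,8R)-3,5-bis(methoxymethoxy)-2,6,6,11-tetramethyl-9-oxotricyclo[5.4.0.0(2,8)]undec-10-en-4-yl (2Z)-2-methylbut-2-enoate
Conditions: LiN(SiMe3)2 (1.05 equiv), THF, −78 °C; then 17 (1.5 equiv), −78 to 0 °C; aq. NH4Cl
Reagents that add atoms: none
Why: Alkoxide acylation with the anhydride esterifies C1, the only free hydroxyl, while O–H deprotonation outruns γ-deprotonation of the enone at −78 °C, and the absence of a nucleophilic amine catalyst avoids Z-to-E isomerisation to the tiglate.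

**Step 12**
Reactants: 18 (1R,2R,3S,4R,5S,7S,8R)-3,5-bis(methoxymethoxy)-2,6,6,11-tetramethyl-9-oxotricyclo[5.4.0.0(2,8)]undec-10-en-4-yl (2Z)-2-methylbut-2-enoate
Product: 20 (1R,2R,3S,4R,5S,7S,8R)-3,5-dihydroxy-2,6,6,11-tetramethyl-9-oxotricyclo[5.4.0.0(2,8)]undec-10-en-4-yl (2Z)-2-methylbut-2-enoate, via bis(bromomethyl) ether 19 (not isolated)
Conditions: Me2BBr (5 equiv), CH2Cl2, −78 °C; then THF/sat. aq. NaHCO3, −78 °C to rt
Reagents that add atoms: none
Why: Lewis-acid acetal cleavage with bromodimethylborane: the boron binds the terminal methoxy oxygen of each MOM group and bromide gives the bromomethyl ether, which hydrolyses to the carbinol on bicarbonate work-up; with no protic nucleophile present the angelate is neither transesterified nor isomerised, and the enone and cyclobutane are untouched at −78 °C.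

**Step 13**
Reactants: 20 (1R,2R,3S,4R,5S,7S,8R)-3,5-dihydroxy-2,6,6,11-tetramethyl-9-oxotricyclo[5.4.0.0(2,8)]undec-10-en-4-yl (2Z)-2-methylbut-2-enoate; 17 angelic anhydride
Product: 21 (1R,2R,3S,4R,5S,7S,8R)-2,6,6,11-tetramethyl-9-oxotricyclo[5.4.0.0(2,8)]undec-10-ene-3,4,5-triyl tris[(2Z)-2-methylbut-2-enoate] (CNP0330079.1)
Conditions: LiN(SiMe3)2 (2.1 equiv), THF, −78 °C; then 17 (4 equiv), −78 to 0 °C; aq. NH4Cl
Reagents that add atoms: none
Why: Alkoxide acylation with excess anhydride esterifies both neopentyl-type carbinols (C2 and C11), each from its own molecule of anhydride, with Z geometry retained; any 1,2-acyl shift between neighbouring alkoxides is harmless because all three esters are the same.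

**Compound list**
1 | (S)-pantolactone, (3S)-3-hydroxy-4,4-dimethyloxolan-2-one | O[C@@H]1C(=O)OCC1(C)C | starting material
2 | (3S)-3-(methoxymethoxy)-4,4-dimethyloxolan-2-one | COCO[C@@H]1C(=O)OCC1(C)C | intermediate
3 | (3S)-3-(methoxymethoxy)-4,4-dimethyloxolan-2-ol (anomers) | COCO[C@@H]1C(O)OCC1(C)C | intermediate
4 | 3-(trimethylsilyl)prop-2-yn-1-ol | C[Si](C)(C)C#CCO | starting material
5 | [3-(methoxymethoxy)prop-1-yn-1-yl]trimethylsilane | COCOCC#C[Si](C)(C)C | intermediate
6 | [1-(methoxymethoxy)-3-(trimethylsilyl)prop-2-yn-1-yl]lithium | COCOC([Li])C#C[Si](C)(C)C | intermediate (not isolated)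
7 | [3-(methoxymethoxy)-1-(trimethylsilyl)propa-1,2-dien-1-yl]zinc bromide (racemic) | COCOC=C=C([Zn]Br)[Si](C)(C)C | intermediate (not isolated)
8 | (3S,4R,5S)-3,5-bis(methoxymethoxy)-2,2-dimethyl-7-(trimethylsilyl)hept-6-yne-1,4-diol | C[Si](C)(C)C#C[C@H](OCOC)[C@H](O)[C@@H](OCOC)C(C)(C)CO | intermediate
9 | (4S,5R)-4-(methoxymethoxy)-5-[(1S)-1-(methoxymethoxy)-3-(trimethylsilyl)prop-2-yn-1-yl]-3,3-dimethyloxolan-2-ol (anomers) | C[Si](C)(C)C#C[C@H](OCOC)[C@@H]1OC(O)C(C)(C)[C@@H]1OCOC | intermediate
10 | diethyl [(2E)-3-cyano-2-methylprop-2-en-1-yl]phosphonate (sold as E/Z mixture) | CCOP(=O)(OCC)C/C(C)=C/C#N | starting material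
11 | (2E,4E,7S,8R,9S)-8-hydroxy-7,9-bis(methoxymethoxy)-3,6,6-trimethyl-11-(trimethylsilyl)undeca-2,4-dien-10-ynenitrile | C[Si](C)(C)C#C[C@H](OCOC)[C@H](O)[C@@H](OCOC)C(C)(C)/C=C/C(C)=C/C#N | intermediate (not isolated)
12 | (2E,4E,7S,8S,9S)-8-hydroxy-7,9-bis(methoxymethoxy)-3,6,6-trimethylundeca-2,4-dien-10-ynenitrile | C#C[C@H](OCOC)[C@H](O)[C@@H](OCOC)C(C)(C)/C=C/C(C)=C/C#N | intermediate
13 | (2E,4E,7S,8S,9S)-8-hydroxy-7,9-bis(methoxymethoxy)-3,6,6-trimethylundeca-2,4-dien-10-ynal | C#C[C@H](OCOC)[C@H](O)[C@@H](OCOC)C(C)(C)/C=C/C(C)=C/C=O | intermediate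
14 | (2E,4E,7S,8S,9S,10E)-7,9-bis(methoxymethoxy)-3,6,6,10-tetramethylcycloundeca-2,4,10-triene-1,8-diol (C1 epimers) | OC1/C=C(C)/C=C/C(C)(C)[C@H](OCOC)[C@@H](O)[C@@H](OCOC)/C(C)=C/1 | intermediate
15 | (2E,4E,7S,8S,9S,10E)-8-hydroxy-7,9-bis(methoxymethoxy)-3,6,6,10-tetramethylcycloundeca-2,4,10-trien-1-one | O=C1/C=C(C)/C=C/C(C)(C)[C@H](OCOC)[C@@H](O)[C@@H](OCOC)/C(C)=C/1 | intermediate
16 | (1R,2R,3S,4R,5S,7S,8R)-4-hydroxy-3,5-bis(methoxymethoxy)-2,6,6,11-tetramethyltricyclo[5.4.0.0(2,8)]undec-10-en-9-one | O[C@@H]1[C@@H](OCOC)C(C)(C)[C@@H]2[C@H]3C(=O)C=C(C)[C@@H]2[C@@]3(C)[C@@H]1OCOC | intermediate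
17 | angelic anhydride, (2Z)-2-methylbut-2-enoic anhydride | C/C=C(/C)C(=O)OC(=O)/C(C)=C\C | starting material
18 | (1R,2R,3S,4R,5S,7S,8R)-3,5-bis(methoxymethoxy)-2,6,6,11-tetramethyl-9-oxotricyclo[5.4.0.0(2,8)]undec-10-en-4-yl (2Z)-2-methylbut-2-enoate | C/C=C(/C)C(=O)O[C@@H]1[C@@H](OCOC)C(C)(C)[C@@H]2[C@H]3C(=O)C=C(C)[C@@H]2[C@@]3(C)[C@@H]1OCOC | intermediate
19 | (1R,2R,3S,4R,5S,7S,8R)-3,5-bis(bromomethoxy)-2,6,6,11-tetramethyl-9-oxotricyclo[5.4.0.0(2,8)]undec-10-en-4-yl (2Z)-2-methylbut-2-enoate | C/C=C(/C)C(=O)O[C@@H]1[C@@H](OCBr)C(C)(C)[C@@H]2[C@H]3C(=O)C=C(C)[C@@H]2[C@@]3(C)[C@@H]1OCBr | intermediate (not isolated)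
20 | (1R,2R,3S,4R,5S,7S,8R)-3,5-dihydroxy-2,6,6,11-tetramethyl-9-oxotricyclo[5.4.0.0(2,8)]undec-10-en-4-yl (2Z)-2-methylbut-2-enoate | C/C=C(/C)C(=O)O[C@@H]1[C@@H](O)C(C)(C)[C@@H]2[C@H]3C(=O)C=C(C)[C@@H]2[C@@]3(C)[C@@H]1O | intermediate
21 | CNP0330079.1, (1R,2R,3S,4R,5S,7S,8R)-2,6,6,11-tetramethyl-9-oxotricyclo[5.4.0.0(2,8)]undec-10-ene-3,4,5-triyl tris[(2Z)-2-methylbut-2-enoate] | C/C=C(/C)C(=O)O[C@@H]1[C@@H](OC(=O)/C(C)=C\C)C(C)(C)[C@@H]2[C@H]3C(=O)C=C(C)[C@@H]2[C@@]3(C)[C@@H]1OC(=O)/C(C)=C\C | target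

**Step count**
Total: 13 steps. Longest linear sequence: 12 steps (steps 1, 2 and 4 to 13; step 3 is a one-step side branch).

**Three steps most likely to fail**

Step 8 (the proposed new nickel macrocyclisation) may give oligomers, the exo-cyclised ten-membered ring, conjugate coupling at the dienal, or simple methyl addition. The fallback uses known chemistry and sets out from 12. Zirconium-catalysed carboalumination and iodinolysis (AlMe3, Cp2ZrCl2, water-accelerated, CH2Cl2, −23 °C; then I2) gives (2E,4E,7S,8R,9S,10E)-8-hydroxy-11-iodo-7,9-bis(methoxymethoxy)-3,6,6,10-tetramethylundeca-2,4,10-trienenitrile F1. Reduction with i-Bu2AlH as in step 7 gives the corresponding iodo trienal F2. A Nozaki–Hiyama–Kishi macrocyclisation (CrCl2 in excess, catalytic NiCl2, DMSO/THF, 5 mM) then adds the vinyl iodide to the aldehyde with retention of alkene geometry and returns to the route at 14.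

Step 10 may fail in three ways:
- Regiochemistry: the trienone may close in the parallel sense (C4–C10 and C5–C9) to a 5-4-6 tricycle; simple acyclic hepta-1,6-dien-3-ones tend to follow that five-membered-ring-first mode, so the crossed outcome rests on the steric argument in the Why line.
- Facial selectivity: the wrong face may be chosen relative to the C1, C2 and C11 centres.
- Photostability: product 16 is a verbenone-type enone and may undergo a photochemical 1,3-shift if it is excited.

The fallback sets out from 14, before the oxidation. The same sensitiser and light are applied to the dienyl carbinol, where the C5=C10 alkene is an isolated trisubstituted olefin, so the triplet diene terminus C4 can add only to its unsubstituted end. This diene–alkene [2+2] gives (1R,2R,3S,4R,5S,7S,8R)-3,5-bis(methoxymethoxy)-2,6,6,11-tetramethyltricyclo[5.4.0.0(2,8)]undec-10-ene-4,9-diol F3 (epimers at C9), and MnO2 oxidation of its allylic alcohol returns to the route at 16.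

Step 13 may stall at the two carbinols that sit next to quaternary carbons, a slight excess of amide base may form the enone dienolate and acylate it, or the alkoxides may add reversibly to the enone. The fallback sets out from 20 and builds the last two angelates in place. Acylation of both free carbinols with the saturated, unhindered 2-[bis(2,2,2-trifluoroethoxy)phosphoryl]propanoic acid (DCC, DMAP, CH2Cl2) gives (1R,2R,3S,4R,5S,7S,8R)-2,6,6,11-tetramethyl-4-{[(2Z)-2-methylbut-2-enoyl]oxy}-9-oxotricyclo[5.4.0.0(2,8)]undec-10-ene-3,5-diyl bis{2-[bis(2,2,2-trifluoroethoxy)phosphoryl]propanoate} F4. A twofold Still–Gennari olefination with acetaldehyde (KN(SiMe3)2, 18-crown-6, THF, −78 °C) then forms the two remaining (Z)-2-methylbut-2-enoates and arrives at 21.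

**Further compounds**
F1 | step 8 | (2E,4E,7S,8R,9S,10E)-8-hydroxy-11-iodo-7,9-bis(methoxymethoxy)-3,6,6,10-tetramethylundeca-2,4,10-trienenitrile | I/C=C(C)/[C@H](OCOC)[C@H](O)[C@@H](OCOC)C(C)(C)/C=C/C(C)=C/C#N
F2 | step 8 | (2E,4E,7S,8R,9S,10E)-8-hydroxy-11-iodo-7,9-bis(methoxymethoxy)-3,6,6,10-tetramethylundeca-2,4,10-trienal | I/C=C(C)/[C@H](OCOC)[C@H](O)[C@@H](OCOC)C(C)(C)/C=C/C(C)=C/C=O
F3 | step 10 | (1R,2R,3S,4R,5S,7S,8R)-3,5-bis(methoxymethoxy)-2,6,6,11-tetramethyltricyclo[5.4.0.0(2,8)]undec-10-ene-4,9-diol (C9 epimers) | O[C@@H]1[C@@H](OCOC)C(C)(C)[C@@H]2[C@H]3C(O)C=C(C)[C@@H]2[C@@]3(C)[C@@H]1OCOC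
F4 | step 13 | (1R,2R,3S,4R,5S,7S,8R)-2,6,6,11-tetramethyl-4-{[(2Z)-2-methylbut-2-enoyl]oxy}-9-oxotricyclo[5.4.0.0(2,8)]undec-10-ene-3,5-diyl bis{2-[bis(2,2,2-trifluoroethoxy)phosphoryl]propanoate} (mixed at the phosphonate-bearing carbons) | C/C=C(/C)C(=O)O[C@@H]1[C@@H](OC(=O)C(C)P(=O)(OCC(F)(F)F)OCC(F)(F)F)C(C)(C)[C@@H]2[C@H]3C(=O)C=C(C)[C@@H]2[C@@]3(C)[C@@H]1OC(=O)C(C)P(=O)(OCC(F)(F)F)OCC(F)(F)F
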